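I freeze the substrate. The maple run is charged with 100 mM of substrate against 50.0 mM of partner, so partner is the limiting reagent and its fall should set the course of the batch.

| flask | substrate | partner | free catalyst | time |
|---|---|---|---|---|
| ash | 100 mM | 150 mM | 3.00 mM |  |
| birch | 40.0 mM | 90.0 mM | 3.00 mM |  |
| alder | 300 mM | 150 mM | 3.00 mM |  |
| maple | 100 mM | 50.0 mM | 3.00 mM | 76 min |

| run | time / min | [product] / mM |
|---|---|---|
| ash run | 3.0 | 2.8 |
| ash run | 4.8 | 4.0 |
| ash run | 7.6 | 7.8 |
| ash run | 12 | 12.9 |
| ash run | 19 | 20.7 |
| ash run | 30 | 34.8 |
| ash run | 48 | 51.3 |
| ash run | 76 | 74.8 |
| birch run | 3.0 | 1.7 |
| birch run | 4.8 | 2.3 |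
| birch run | 7.6 | 5.0 |
| birch run | 12 | 5.9 |
| birch run | 19 | 9.0 |
| birch run | 30 | 12.1 |
| birch run | 48 | 18.7 |
| birch run | 76 | 26.5 |
| alder run | 3.0 | 1.2 |
| alder run | 4.8 | 5.5 |
| alder run | 7.6 | 6.8 |
| alder run | 12 | 12.2 |
| alder run | 19 | 26.7 |
| alder run | 30 | 54.1 |
| alder run | 48 | 98.7 |
| alder run | 76 | 132.0 |

(scatter of a reading: 1 mM)

- reaction order in [partner] at the outset, round the charge of the ash run, defined at two percent of the substrate turned into product
- reaction order in [substrate] at the outset, round the charge of the ash run, defined at two percent of the substrate turned into product (one fixed amount of product, the same in the runs compared)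
- the birch run starts with 60.0 mM less of substrate and of partner than the ash run, and with no product. Compared where both hold the same amount of substrate, once fifteen percent of what the birch run was charged with has turned into product, is the birch run faster, slower or alike (within a tenth)?
- product in the maple run at 76 min, as a share of the substrate charged

- Overall: substrate + partner -> product, with free catalyst as catalyst.
- Constant volume, constant temperature.
- The analysis sees a species whether free or bound.
- "The second partner" is partner.
- An order is taken over about fifteen percent of the charge, up and down.

If the rate follows partner and hardly feels substrate, partner decays pseudo-first-order. I call κ the logarithm of partner charged over partner left, divided by time, with partner left being charge minus product. I take order one in partner as an assumption, since no earlier pair of runs changes partner with substrate held equal. The ash run at 12 min gives κ = 0.00749 /min, and this puts the maple run at 21.7 mM by 76 min.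

My first doubt is the freeze itself. The alder run, with 300 mM of substrate, reads 0.00707 /min at 12 min, which is slightly less than the ash run, so the substrate order between these two charges reads −0.0531, near zero. The birch run, with 40.0 mM of substrate, reads lower at 19 min, 0.00555 /min. But the maple run ends near 78.3 mM of substrate, and the ash run holds 79.3 mM at 19 min, so the two cover about the same range.

My second doubt is worse, because κ is not constant in the ash run: at 48 min it reads 0.00872 /min, more than at 12 min, with 51.3 mM of product present. So I freeze κ at equal product instead of equal time. The ash run has made 20.7 mM at 19 min, close to the maple estimate, and there it gives the equal-product partner constant, 0.00782 /min. The maple run then comes to 22.4 mM, or 22.4% of its substrate, and the scatter of that one reading moves this by about 0.854 mM. Where the birch and ash runs hold equal substrate, the birch run has 60.0 mM less product, so I call it slower.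

The forecast gives order 1 in partner (0.7 to 1.2), 0 in substrate (−0.3 to 0.3), the birch run slower, and 22% for the maple run (18% to 27%), holding that “product accelerates the reaction”.

The maple run gives 22.6%, the orders are 1.0 in partner and 0.087 in substrate, and the birch run is slower. The steps are these:

    free catalyst + substrate ⇌ catalyst-substrate complex, settled at all times (31.10 /M)
    catalyst-substrate complex + partner → product + free catalyst (3.426 /M/min)
    substrate + partner + product → 2 product (1.680 /M²/min)
    catalyst-substrate complex + substrate ⇌ doubly bound catalyst, settled at all times (2.920 /M)

At the outset, where two percent of the substrate of the ash run has turned into product, the alder run goes at 0.93 of the ash rate. Carried to the birch run, 0.00782 /min puts a quarter of its substrate turned at 15.1 min. The birch run takes 22.5 min, which reads as κ = 0.00523 /min.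

(All runs were generated by integration with made-up constants.)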